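All constants stand for no real mixture; the flask was simulated.

Do not expect a doubled catalyst charge to double the rate at a given conversion: one step of the scheme turns catalyst into spent catalyst as the run goes.

substrate 20 mM; coupling partner 60.0 mM; free catalyst 100 µM

    substrate + free catalyst ⇌ catalyst intermediate A (K1 = 200 M⁻¹, k1 = 2190 M⁻¹ s⁻¹)
    coupling partner + catalyst intermediate A → catalyst intermediate B (k2 = 155 M⁻¹ s⁻¹)
    catalyst intermediate B → free catalyst + target (k3 = 10.5 s⁻¹)
    catalyst intermediate A → spent catalyst (k4 = 0.0461 s⁻¹)
    2 coupling partner → self-condensation product (k5 = 0.127 M⁻¹ s⁻¹)

1. the form that holds most of the catalyst when 20 % of the substrate are converted (catalyst intermediate B / catalyst intermediate A / free catalyst / spent catalyst)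
2. its share of the catalyst then
3. factor on the rate of making target when 20 % of the substrate are converted if free catalyst is charged twice over
4. factor on the rate when 20 % of the substrate are converted if free catalyst is charged at 1000 µM instead

The decision for the next run is how much catalyst to charge. Divide the rate of coupling by the rate at which intermediate A turns into spent catalyst. Intermediate A stands in both rates, so it drops out, and time with it:

rate constant of coupling × coupling partner ÷ rate constant of loss = 155 M⁻¹ s⁻¹ × 60.0 mM ÷ 0.0461 s⁻¹ = 202

Call this the turnover allowance, the couplings made per catalyst lost, taken here with the partner at its charge. Assuming each coupling ends as target, the loss follows the target made rather than the clock: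

spent at 20 % conversion = 20 % × 20 mM ÷ 202 = 19.8 µM, or 19.8 % of the catalyst charged

Take the same loss from a larger charge, and compare what remains alive:

doubled charge: 2.25

charge of 1000 µM: 12.2

The allowance times the charge gives 20.2 mM of target, level with the substrate with the partner still at its charge. But self-condensation alone gives the partner a first half-life of 65.6 s, so expect the allowance to shrink during the run, and charge more catalyst.

With substrate and partner taken at their charges, coupling within the live catalyst is slower than release, and free catalyst binds faster than intermediate A leaves by unbinding and coupling together. I therefore name intermediate A as the resting state, at 34.1 % of the catalyst.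

The forecast says catalyst intermediate A at 35 %, with factors of 2.4 and 13.8. Both factors stand above mine, and its ground is “leaving less time for the coupling partner to self-condense”.

The simulation gives catalyst intermediate A at 35.1 %, with factors of 2.42 and 13.9. Watch intermediate B on repeating the run: the forecast's resting state is wrong in a run where it stands over intermediate A, and in the base flask it holds 24.6 %. In the base flask, self-condensation uses coupling partner at 2.2 times the rate of coupling at 16.1 s, and target per catalyst charged reads 120 at 500 s, with spent catalyst at >99.9 %, below the allowance of 202. In the flask charged with 1000 µM, the allowance puts the spent share at 1.98 %, and the rate at 20 % conversion comes out 13.9 times the base flask's, above the 12.2 reckoned with the partner held at its charge.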